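**Plan**

- Cuts: first the three phenolic O–CH3 bonds (the phloroglucinol hydroxyls travel as methyl ethers), then the bond between the ketone carbon C1 and chain carbon C2, then the bond between chain carbon C11 and its phenyl ring.
- Enabling feature: the aryl ketone carbon C1 heads an unbranched run of ten methylenes (C2 to C11). The C1–C2 bond is therefore what forms when the formyl C–H of an aryl aldehyde adds across the terminal C=C of a 1-alkene. Both ring carbons ortho to the acyl group carry oxygen, so the ring offers no ortho C–H to a directed metal.
- Forward order: a phenyl group is joined to the ω-carbon of a C10 bromoalkene, the resulting 1-alkene is acylated at its terminal carbon by the trimethoxybenzaldehyde, and the methyl ethers are cleaved. No ring is formed; both benzene rings are bought.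
- Stereochemistry: the target has no stereocentre and no stereogenic double bond, so nothing has to be controlled.

Key step: step 2

**Route**

Step 1
Reactants: 1 10-bromodec-1-ene; 2 phenylmagnesium bromide (PhMgBr)
Product: 3 10-phenyldec-1-ene
Conditions: PhMgBr (1.3 equiv), Li2CuCl4 (3 mol%), THF, -10 °C to rt
Reagents that add atoms: none
Why: Copper-catalysed Grignard cross-coupling of the Kochi type, in which the organocopper ate species formed from PhMgBr and catalytic Li2CuCl4 displaces the primary bromide while the remote terminal alkene stays untouched.

Step 2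
Reactants: 4 2,4,6-trimethoxybenzaldehyde; 3 10-phenyldec-1-ene
Product: 7 11-phenyl-1-(2,4,6-trimethoxyphenyl)undecan-1-one, via pyridyl aldimine 5 (not isolated), via pyridyl ketimine 6 (not isolated)
Conditions: RhCl(PPh3)3 (5 mol%), 2-amino-3-picoline (0.5 equiv), PhCO2H (10 mol%), 3 (1.5 equiv), toluene, 130 °C, sealed tube; then 1 M HCl, THF, rt
Reagents that add atoms: 2-amino-3-picoline, Cc1cccnc1N (its atoms sit in 5 and 6 only and leave again on hydrolysis); water, O (returns the carbonyl oxygen when 6 is hydrolysed to 7)
Why: Chelation-assisted hydroacylation through a transient aldimine: 4 condenses with 2-amino-3-picoline under benzoic acid catalysis to aldimine 5, whose pyridine nitrogen steers monovalent rhodium into the iminoacyl C–H bond to give a five-membered trivalent rhodium hydride chelate. Alkene 3 then inserts into the Rh–H bond with the metal going to the terminal carbon, and C–C reductive elimination gives ketimine 6, which the water released in the condensation and the acidic work-up hydrolyse to 7 with return of the amine. The closest known reaction is the RhCl(PPh3)3/2-amino-3-picoline hydroacylation of 1-alkenes with aromatic aldehydes, electron-rich ones included. No ring closes and no stereocentre forms. The step needs linear rather than branched addition and acylation rather than decarbonylation: the monosubstituted alkene with its unbranched chain puts the bulky metal on C1, internal alkenes formed by isomerisation react far more slowly and can walk back to the terminal alkyl, and the chelated iminoacyl cannot extrude CO. Both positions ortho to the imine carbon bear methoxy groups, which rules out the directed ortho C–H alkylation that aryl ketimines can otherwise undergo.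

Step 3
Reactants: 7 11-phenyl-1-(2,4,6-trimethoxyphenyl)undecan-1-one
Product: 8 11-phenyl-1-(2,4,6-trihydroxyphenyl)undecan-1-one (target)
Conditions: BBr3 (6 equiv), CH2Cl2, -78 °C to rt; then ice-water
Reagents that add atoms: none
Why: Lewis-acid cleavage of aryl methyl ethers, in which BBr3 binds each ether oxygen (the two ortho ethers assisted by chelation to the ketone) and bromide removes the methyl group by SN2, a standard way from 2,4,6-trimethoxyphenyl ketones to acylphloroglucinols that leaves the saturated chain and the terminal phenyl ring alone.

**Compound list**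

1 | 10-bromodec-1-ene | C=CCCCCCCCCBr | starting material
2 | phenylmagnesium bromide | Br[Mg]c1ccccc1 | starting material
3 | 10-phenyldec-1-ene | C=CCCCCCCCCc1ccccc1 | intermediate
4 | 2,4,6-trimethoxybenzaldehyde | COc1cc(OC)c(C=O)c(OC)c1 | starting material
5 | (E)-N-(3-methylpyridin-2-yl)-1-(2,4,6-trimethoxyphenyl)methanimine | COc1cc(OC)c(/C=N/c2ncccc2C)c(OC)c1 | intermediate (not isolated)
6 | N-(3-methylpyridin-2-yl)-11-phenyl-1-(2,4,6-trimethoxyphenyl)undecan-1-imine | COc1cc(OC)c(C(CCCCCCCCCCc2ccccc2)=Nc2ncccc2C)c(OC)c1 | intermediate (not isolated)
7 | 11-phenyl-1-(2,4,6-trimethoxyphenyl)undecan-1-one | O=C(CCCCCCCCCCc1ccccc1)c1c(OC)cc(OC)cc1OC | intermediate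
8 | 11-phenyl-1-(2,4,6-trihydroxyphenyl)undecan-1-one | O=C(CCCCCCCCCCc1ccccc1)c1c(O)cc(O)cc1O | target

**Count**

Total steps: 3. Longest linear sequence: 3 steps (1 to 3 to 7 to 8).

**Steps most likely to fail**

1. Step 2 (key step). The formyl group flanked by two methoxy groups may condense slowly with the aminopicoline, and C–H insertion at the crowded aldimine may lag behind rhodium hydride isomerisation of the terminal alkene to unreactive internal alkenes. The fallback sets out from alkene 3 and comes back at ketone 7 by polar chemistry. Peroxide-initiated anti-Markovnikov addition of HBr to 3 (HBr, (PhCO2)2, hexane, 0 °C) should give 1-bromo-10-phenyldecane F1. Mg turnings in THF would convert it into (10-phenyldecyl)magnesium bromide F2. Addition of this Grignard reagent to aldehyde 4 (THF, 0 °C, NH4Cl work-up) should give racemic 11-phenyl-1-(2,4,6-trimethoxyphenyl)undecan-1-ol F3. Buffered Dess–Martin oxidation (DMP, NaHCO3, CH2Cl2, rt) would take this acid-sensitive benzylic carbinol to 7.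

2. Step 3. After fast, chelation-assisted cleavage of the two ortho ethers, removal of the para methyl group may stall. Forcing it with more BBr3 or heat invites acid-promoted loss of the acyl group from the very electron-rich ring. The fallback sets out from alkene 3 and comes back at target 8 with benzyl in place of methyl. Vilsmeier–Haack formylation of commercial 1,3,5-tris(benzyloxy)benzene (POCl3, DMF; aqueous NaOAc) would give 2,4,6-tris(benzyloxy)benzaldehyde F4. Under the conditions of step 2, F4 and 3 should pass through (E)-N-(3-methylpyridin-2-yl)-1-[2,4,6-tris(benzyloxy)phenyl]methanimine F5 and N-(3-methylpyridin-2-yl)-11-phenyl-1-[2,4,6-tris(benzyloxy)phenyl]undecan-1-imine F6 to 11-phenyl-1-[2,4,6-tris(benzyloxy)phenyl]undecan-1-one F7. Hydrogenolysis (H2, Pd/C, EtOAc, rt) should then free the three phenols under neutral conditions and give 8; the hydrogen-bonded, electron-rich aryl ketone is expected to resist reduction.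

3. Step 1. Transfer of the aryl group from magnesium to copper may be slow, so that biphenyl formation, bromine–magnesium exchange and dehydrobromination of the alkyl bromide compete. The fallback sets out from bromide 1 and comes back at alkene 3 with the polarity reversed. Mg in THF would turn 1 into dec-9-en-1-ylmagnesium bromide F8. Kumada–Corriu coupling of F8 with bromobenzene under NiCl2(dppp) (1 mol%, Et2O/THF, reflux) should give 3.

**Further compounds**

F1 | step 2 | 1-bromo-10-phenyldecane | BrCCCCCCCCCCc1ccccc1
F2 | step 2 | (10-phenyldecyl)magnesium bromide | Br[Mg]CCCCCCCCCCc1ccccc1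
F3 | step 2 | 11-phenyl-1-(2,4,6-trimethoxyphenyl)undecan-1-ol (racemic) | OC(CCCCCCCCCCc1ccccc1)c1c(OC)cc(OC)cc1OC
F4 | step 3 | 2,4,6-tris(benzyloxy)benzaldehyde | O=Cc1c(OCc2ccccc2)cc(OCc2ccccc2)cc1OCc1ccccc1
F5 | step 3 | (E)-N-(3-methylpyridin-2-yl)-1-[2,4,6-tris(benzyloxy)phenyl]methanimine | Cc1cccnc1/N=C/c1c(OCc2ccccc2)cc(OCc2ccccc2)cc1OCc1ccccc1
F6 | step 3 | N-(3-methylpyridin-2-yl)-11-phenyl-1-[2,4,6-tris(benzyloxy)phenyl]undecan-1-imine | Cc1cccnc1N=C(CCCCCCCCCCc1ccccc1)c1c(OCc2ccccc2)cc(OCc2ccccc2)cc1OCc1ccccc1
F7 | step 3 | 11-phenyl-1-[2,4,6-tris(benzyloxy)phenyl]undecan-1-one | O=C(CCCCCCCCCCc1ccccc1)c1c(OCc2ccccc2)cc(OCc2ccccc2)cc1OCc1ccccc1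
F8 | step 1 | dec-9-en-1-ylmagnesium bromide | C=CCCCCCCCC[Mg]Br
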